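The ratio 8.00 is what I reckon with: the time allowed, 10 d, over the substrate half-life read in zeta, 1.25 d, where the substrate stands at 50.0%. I call it the half-life count. Two extreme versions of the flask give estimates of the substrate left at the end, not bounds. If the rate follows the substrate and not the reagent (pseudo-first-order), each half-life halves what stands, and the count leaves 0.391%. If the rate follows substrate times reagent, charged equal here, the remainder goes as one over one plus the count, which leaves 11.1%.

| setting | eta | zeta | midnight | winter |
|---|---|---|---|---|
| substrate | 0.078 M | 0.078 M | 0.078 M | 0.078 M |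
| reagent | 0.078 M | 0.078 M | 0.0780 M | 0.0780 M |
| scavenger | 0.053 M | 0.078 M | 0.0620 M | 0.0940 M |
| free catalyst | 3.9 mM | 3.9 mM | 3.9 mM | 3.9 mM |
| remark | run made earlier | run made earlier |  |  |
| time |  |  | 10 d | 10 d |

| run | time / d | substrate / % | product / % |
|---|---|---|---|
| eta | 0.625 | 71.6 | 26.5 |
| eta | 0.833 | 63.9 | 36.1 |
| eta | 1.67 | 37.9 | 61.3 |
| eta | 2.50 | 23.1 | 78.1 |
| eta | 4.00 | 8.3 | 92.2 |
| eta | 8.00 | 1.6 | 99.1 |
| zeta | 0.500 | 77.6 | 21.6 |
| zeta | 1.25 | 50.0 | 52.9 |
| zeta | 2.50 | 23.0 | 78.3 |
| zeta | 4.00 | 6.2 | 94.0 |
| zeta | 5.00 | 3.5 | 96.8 |
| zeta | 8.00 | 2.3 | 100.6 |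

(readings scatter by 1 percentage point)

1. part of the substrate that has reacted at the end, midnight
2. part of the substrate that has reacted at the end, winter
3. what raising the concentration of scavenger from its lowest to its highest value here does to the part of the substrate that has reacted (changes below 5 percentage points count as none) (no change / it falls / it rises)

I hold both against the readings. At 8.00 d the count is 6.40, so the extremes leave 1.18% and 13.5%. Eta shows 1.6% and zeta 2.3%, lower than the second extreme, so I stand near the first. The first is no floor, though: at 5.00 d it leaves 6.25%, and zeta reads lower, 3.5%. Eta and zeta hold 0.053 M and 0.078 M of scavenger, yet at 2.50 d they read 23.1% and 23.0%. I therefore use one half-life for midnight and winter and commit to 99.6% reacted in each, with no change, although winter's 0.0940 M lies above the charges tried.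

The forecast gives 99.6% for midnight, 99.3% for winter, and no change. On midnight we agree; winter it sets lower than I do, noting that “excess scavenger might tie up catalyst”.

The flask gives 99.6% for midnight and 99.7% for winter, no change, with a change of 0.13 percentage points. Free scavenger at the end stands at 0% in midnight and 17.0% in winter. Against the 0.391% of the count, the substrate left is 0.39% in midnight and 0.26% in winter.

    catalyst intermediate C → free catalyst + product (k = 1.30 /min)
    reagent + released group ⇌ idle adduct, settled at all times (K = 32.0 /M)
    scavenger + released group → scavenged by-product (k = 0.170 /M/min)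
    reagent + free catalyst ⇌ catalyst intermediate A (K = 17.0 /M, k = 0.940 /M/min)
    substrate + catalyst intermediate B → catalyst intermediate C (k = 0.940 /M/min)
    catalyst intermediate A → released group + catalyst intermediate B (k = 0.0160 /min)

The neighbour flask is winter with 0.0016 M of free catalyst. If the half-life stretches inversely with catalyst, the count falls to 3.28 and leaves 10.3%. The flask leaves 4.88%, so the reckoning gives twice the substrate found, and 95.1% has reacted.

All runs were generated by integration from invented constants.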